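50.0% of the J charged is the most DEEG that red or amber can hold, and the examination starts there.

the same everywhere: J 11 mM; Z 6.6 mM (held)
- midnight: E 1.8 equiv; temperature −15 °C; run made earlier
- autumn: E 2.2 equiv; temperature −4 °C; run made earlier
- violet: E 3.00 equiv; temperature 0 °C; time 4.0 min
- red: E 1.00 equiv; temperature 0 °C; time 4.0 min
- ochre: E 3.00 equiv; temperature −20 °C; time 4.0 min
- amber: E 1.00 equiv; temperature −20 °C; time 4.0 min

| midnight: time / min | midnight: DEEG / % | autumn: time / s | autumn: DEEG / % |
|---|---|---|---|
| 1.00 | 48.1 | 15.0 | 16.5 |
| 2.00 | 67.2 | 40.0 | 63.2 |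
| 3.00 | 73.3 | 60.0 | 80.4 |
| 4.00 | 75.4 | 120 | 87.4 |

(each reading ± 0.5 percentage points)

- J is a solid; its amount is given per volume of the solution
- at the start none of G is dissolved
- what may be going on: D + E -> DE; E + G -> EG; DE + EG -> DEEG; D + EG -> DEG; Z <-> G; J <-> D
- at the start none of J is in solution
- what has only dissolved of J counts as not reacted

- ranking by amount of DEEG, in percent of the J charged, from high to low, at 4.0 min (violet / red / ochre / amber)
- the amount of DEEG, in percent of the J charged of the flask you put first, at 4.0 min
- the amount of DEEG, in percent of the J charged of the flask you put last, at 4.0 min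

Where does that figure come from? By the listed steps, one DEEG holds two E, one from DE and one from EG, so DEEG cannot pass the equivalents of E divided by two. This is the ceiling, and at 1.00 equiv E is the limiting reagent.

And in violet and ochre? There the ceiling is 150%, which J cannot fill, so J is the limiting reagent and the cap is the J charged.

Is 4.0 min long enough to reach a plateau? The midnight run at −15 °C approaches its last reading with a time constant of about 0.780 min, read from its first and third readings. The asked time is 5.13 such constants, and although ochre and amber are colder, I reckon with plateaus.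

But a ceiling is no forecast: how far below it does a flask stop? E can also sit where it makes no DEEG, in DEG, in EG or in DE without a partner. So I name the gap, the ceiling minus the DEEG reached. The midnight run has a ceiling of 90.0% and a last reading of 75.4%, so its gap is 15 percentage points.

Why should that gap hold when E is scarcer? Nothing guarantees it; I freeze it as a first guess. That puts red and amber both near 35.4%, and this reckoning cannot rank the two. Violet and ochre, with more E than autumn's 2.2 equiv, I put above autumn's 87.4%.

The forecast gives violet > ochre > red > amber, with 92% first and 27% last for amber, lower than my figure, on the ground that “at −20 °C, k ≈ 0.5–0.8 /min, and 4 min is incomplete”.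

The flasks give violet > ochre > amber > red: violet 92.1%, ochre 88.6%, amber 23.7%, red 21.3%.

    D + E → DE (k = 5.70 M⁻¹ s⁻¹, Ea = 39.0 kJ mol⁻¹)
    E + G → EG (k = 5.10 M⁻¹ s⁻¹, Ea = 38.0 kJ mol⁻¹)
    DE + EG → DEEG (k = 7.20 M⁻¹ s⁻¹, Ea = 38.0 kJ mol⁻¹)
    D + EG → DEG (k = 7.10 M⁻¹ s⁻¹, Ea = 44.0 kJ mol⁻¹)
    Z ⇌ G, rate k5*(csat - [G]) (kL = 0.0780 s⁻¹)
    J ⇌ D, rate k6*(cs6 - [D]) while solid is left; crystals form when [D] > cs6 (solubility = 4.00 mM, k = 0.350 s⁻¹)
    (constants at −20 °C)

Red ends at 21.3% with E at 0% of its charge, so its gap is 29 points, wider than the 15 points of the midnight run, and my 35.4% stood too high. Now freeze red's gap and take the neighbour of violet with 1.20 equiv of E at 0 °C: its ceiling is 60.0%, and less the gap that leaves 31.0%. That flask gives 30.9% of DEEG, beside 20.4% of DEG and 37.7% of DE, with E at 0%.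

The numbers in the tables were computed with made-up constants; the scatter is artificial.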